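## The problem

CNP0221003.1 (28) is a bicyclo[3.2.1]oct-2-en-8-one: a cyclopentanone (C1, C8, C5, C6, C7) and a cyclohexene (C1–C5 plus C8) share the bridge C1–C8–C5, so the seven-membered ring C1–C7 is spanned by the carbonyl carbon. Both bridgeheads are quaternary (allyl on C1, methoxy on C5) and lie between three further stereocentres: C4 (acetoxy, axial on the six-membered ring, on the side of C8), C6 (aryl, exo, on the side of C8) and C7 (methyl, endo). The bridgeheads can only be cis, so once the bicycle exists its shape can set C6 and C7 together, because a planar C8 carbonyl leaves the exo face of a C6=C7 double bond open. C4 is different: an axial oxygen there is 1,3-diaxial to whatever C8 carries, so a C8 ketal favours the wrong (equatorial) epimer. The functionality is fragile. The C2=C3 methyl enol ether does not survive aqueous acid; the acetate and any free C4 hydroxyl are β to the C8 ketone, so base invites acyl loss and retro-aldol opening of C4–C5; and the allyl group rules out late hydrogenation. The enabling feature is the three-carbon bridge C2–C3–C4, oxygenated on its central carbon and attached through both ends to the 1,4-positions of a five-membered ring whose fifth carbon is the ketone C8. That is the formal adduct of a 2-oxyallyl cation and a cyclopentadienone, and the C5 methoxy group makes the diene partner an electron-rich, polarised 1-methoxydiene.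

## Retrosynthesis

Target numbering is used for the bicycle throughout: the side-chain carbon of diene 9 becomes C1, its methoxy-bearing diene carbon C5 and its ketal carbon C8.

**Allyl group (28 ⇒ 27 ⇒ 26 ⇒ 25).** The terminal C=C is cut to aldehyde 27, which goes back through alcohol 26 to silyl ether 25. The allyl group is carried as a 2-silyloxyethyl chain because a free terminal alkene would not survive the hydrogenolysis of the auxiliary and would compete in the arylation of C6=C7. The forward Wittig reaction must pick the aldehyde over the C8 ketone (flanked by two quaternary carbons) and the acetate.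

**C4–O acetate (25 ⇒ 24).** The C4–O bond is cut with inversion: 25 comes from the equatorial allylic alcohol 24 by Mitsunobu esterification with acetic acid. The reason is that the cycloaddition should leave the C4 oxygen equatorial whereas 28 has it axial; inversion and acylation are then one operation. Oxidation to the C4 ketone and reduction was set aside, because hydride would arrive from the open face next to the C8 carbonyl and return the equatorial alcohol.

**Enol ether (24 ⇒ 23 ⇒ 21 ⇒ 20 ⇒ 19).** The O–CH3 bond of the enol ether is cut: 23 arises by O-methylation of enolate 22 from ketone 21. This demands a base-stable group on the C4 oxygen, hence the triethylsilyl ether 21 made from ketol 20. Ketol 20 comes from 19 by hydrogenolysis of the phenylethyl ether. The order is fixed by three facts: the enol ether must follow the last acid step, the hydrogenolysis must precede the enol ether (an allylic C4–O bond and an enol ether double bond would not survive H2 over palladium), and the acetate must follow the enolate chemistry.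

**C6–aryl and C7–H (19 ⇒ 17 + 18).** Cutting the C6–aryl and C7–H bonds gives alkene 17 and boronic acid 18. A syn hydroarylation from the exo face sets C6 and C7 in one step and removes any need to carry the aryl group through the cycloaddition. It requires C8 to be planar, so the ketal of 16 is hydrolysed first (17 ⇒ 16).

**Bicycle (16 ⇒ 9 + 13).** The C1–C2 and C4–C5 bonds are cut together. This removes a ring, both quaternary bridgeheads and three stereocentres at once and leads to two fragments of about equal size: the cyclopentadienone ketal 9 and the chiral silyloxyacrolein acetal 13, the source of cation 14. The forward reaction must join CH2 to C1 (not to C5) and must select one face of the cation. The 5,5-dimethoxy carbon holds the diene s-cis, blocks 1,5-hydrogen shifts and arrives as the masked C8 ketone.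

**Acetal (13 ⇒ 12 ⇒ 10 + 11).** The O–Si bond and one acetal C–O bond are cut: 13 is the silyl enol ether of keto acetal 12, made from 1,1-dimethoxypropan-2-one 10 and 1-phenylethanol 11. A mixed methyl/phenylethyl acetal is preferred to the bis(phenylethyl) acetal because it needs one equivalent of the alcohol and the smaller methoxy group is the one that leaves on ionisation.

**Diene (9 ⇒ 7 ⇒ 6 ⇒ 5 ⇒ 3 ⇒ 1 + 2).** The enol O–CH3 bond of 9 is cut to dienolate 8 of keto ketal 7. Ketone 7 is the oxidation product of hydroxy ketal 6. Compound 6 carries the ketal on the carbon next to the side chain, which is what a hypervalent iodine α-hydroxylation with ketal formation delivers from cyclopentenone 5; direct ketalisation of the corresponding 1,2-dione would go to the other carbonyl. Enone 5 is the aldol condensation product of 2,5-diketone 3, assembled from aldehyde 1 and methyl vinyl ketone 2 by a Stetter reaction. This was preferred to alkylating 3-methylcyclopent-2-enone with a 2-silyloxyethyl iodide, a sluggish electrophile prone to elimination and polyalkylation.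

## Roads not taken

**Alternative 1:** transannular benzoin reaction. The cut is C5–C8. A triazolium-derived carbene would turn the aldehyde of cycloheptenone A1 into an acyl anion equivalent that adds across the ring to the C5 ketone, giving bridgehead alcohol A2 and closing the five- and six-membered rings with one bond.
- Merits: the aryl, methyl and allyl groups and the finished enol ether/acetate array are in place before the bicycle forms. There is no late arylation, no masked allyl group and no inversion at C4; in these respects this road is better than the chosen one.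
- Weak points: A1 is a seven-membered ring with four stereocentres, one of them the quaternary C1 carrying both allyl and formyl, and no short route to it is apparent. Its C4 acetate is α to the C5 ketone and can epimerise under the basic carbene conditions. The aldehyde is neopentyl, which slows formation of the acyl anion equivalent. A2 still needs O-methylation of a tertiary bridgehead α-ketol that can revert by retro-benzoin or retro-aldol under base.
- Comparison: the chosen plan makes the bicycle, both bridgeheads and the bridgehead methoxy group from two simple fragments in one step. It pays with a longer endgame.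

**Alternative 2:** divinylcyclopropane Cope rearrangement. The cut is C4–C5, with C2–C7 as the bond to be broken in the precursor. Heating the endo-vinyl bicyclo[3.1.0]hexenone A3 would give dienone A4 through a boat transition state.
- Merits: the enol ether and the C4 acetate arrive finished, C8 is already a ketone (no ketal hydrolysis before arylation), and the rearrangement is stereospecific. In these respects it is better than the chosen plan.
- Weak points: A3 has two adjacent quaternary cyclopropane carbons on a cyclopentenone and a geometrically defined acetoxy-methoxy vinyl group; the obvious cyclopropanation partner, a cyclopentadienone, is not a usable reagent. The axial acetate of 28 requires the acetoxy group cis to the cyclopropane on the vinyl terminus, i.e. inside the boat, which is the substitution that retards this rearrangement and opens competing pathways. Absolute configuration would need a separate solution.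
- Comparison: the chosen plan has precedented fragment syntheses and a built-in auxiliary, but must invert C4 and unmask C8.

**Alternative 3:** interrupted Nazarov cyclisation. The cuts are C6–C7 and C4–C5. Sc(OTf)3 with a chiral pybox ligand would close divinyl ketone A5 by conrotation, and allylstannane A6 would trap the oxyallyl cation at the methoxy-bearing terminus to give cyclopentanone A7.
- Merits: the trans relation of aryl and methyl follows from alkene geometry and conrotation, so no hydroarylation is needed; four contiguous stereocentres are set in one step. In this respect it is better than the chosen plan.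
- Weak points: only the five-membered ring is formed. The six-membered ring must still be closed at C1–C2, which means creating the quaternary C1 late on a crowded cyclopentanone, after building C3 oxidation level from the vinyl group. Torquoselective catalysis is established for activated divinyl ketones, not for an α-methoxy dienone without a second coordinating carbonyl. Intermolecular capture at the more substituted, methoxy-bearing terminus (not at C1) is uncertain.
- Comparison: the chosen plan closes the bicycle in the key step and leaves only functional-group work, at the price of setting C6 and C7 afterwards.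

Key step: step 8

Assumption: 4-[(tert-butyldiphenylsilyl)oxy]butanal (1) is taken as a catalogue compound; if it must be made, monosilylation of butane-1,4-diol and oxidation add two routine steps.

Assumption: cation 14 is taken to react in its W form on the face anti to the phenyl group of the auxiliary; whichever enantiomer of alcohol 11 delivers the bicycle as drawn is used.

## Route

Step 1
Reactants: 1 4-[(tert-butyldiphenylsilyl)oxy]butanal; 2 but-3-en-2-one
Product: 3 8-[(tert-butyldiphenylsilyl)oxy]octane-2,5-dione
Conditions: 3-benzyl-5-(2-hydroxyethyl)-4-methylthiazolium chloride (0.1 equiv), Et3N, EtOH, 80 °C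
Reagents that add atoms: none
Why: Stetter reaction: the carbene-derived acyl anion equivalent of aliphatic aldehyde 1 adds in conjugate fashion to enone 2, the standard entry to 2,5-diketones of the dihydrojasmone type; the silyl ether is inert and no stereocentre is formed.

Step 2
Reactants: 3 8-[(tert-butyldiphenylsilyl)oxy]octane-2,5-dione
Product: 5 2-{2-[(tert-butyldiphenylsilyl)oxy]ethyl}-3-methylcyclopent-2-en-1-one, via aldol adduct 4 (not isolated)
Conditions: KOtBu (0.5 equiv), tBuOH, 40 °C
Reagents that add atoms: none
Why: Intramolecular aldol condensation: the enolate of the internal CH2 (C6 of 3) adds to the methyl ketone and aldol 4 dehydrates to the tetrasubstituted cyclopentenone, the thermodynamically preferred enone as in the classical jasmone syntheses. An alkoxide in tert-butanol spares the silyl ether.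

Step 3
Reactants: 5 2-{2-[(tert-butyldiphenylsilyl)oxy]ethyl}-3-methylcyclopent-2-en-1-one
Product: 6 3-{2-[(tert-butyldiphenylsilyl)oxy]ethyl}-2,2-dimethoxy-4-methylcyclopent-3-en-1-ol (racemic)
Conditions: PhI(OAc)2 (1.1 equiv), KOH (3 equiv), MeOH, 0 °C to rt
Reagents that add atoms: methanol (CO)
Why: Hypervalent iodine α-hydroxylation with ketal formation (Moriarty oxidation): the α′-enolate attacks iodine, methoxide adds to the carbonyl, the alkoxide displaces iodobenzene to a methoxy epoxide and methoxide opens it at the allylic carbon. The net effect moves the carbonyl oxygen to the α′-carbon and leaves the old carbonyl carbon, next to the side chain, as the dimethyl ketal. The fully substituted β-carbon suppresses conjugate addition of methoxide.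

Step 4
Reactants: 6 3-{2-[(tert-butyldiphenylsilyl)oxy]ethyl}-2,2-dimethoxy-4-methylcyclopent-3-en-1-ol
Product: 7 3-{2-[(tert-butyldiphenylsilyl)oxy]ethyl}-2,2-dimethoxy-4-methylcyclopent-3-en-1-one
Conditions: Pr4N[RuO4] (5 mol%), N-methylmorpholine N-oxide, 4 Å MS, CH2Cl2, rt
Reagents that add atoms: none
Why: Catalytic perruthenate (Ley) oxidation of a secondary alcohol under neutral conditions, chosen because the allylic ketal of 6 does not tolerate acid. Migration of the double bond into conjugation would be harmless, since both isomers give the same dienolate.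

Step 5
Reactants: 7 3-{2-[(tert-butyldiphenylsilyl)oxy]ethyl}-2,2-dimethoxy-4-methylcyclopent-3-en-1-one
Product: 9 1-{2-[(tert-butyldiphenylsilyl)oxy]ethyl}-4,5,5-trimethoxy-2-methylcyclopenta-1,3-diene, via potassium dienolate 8 (not isolated)
Conditions: KN(SiMe3)2, THF, −78 °C; then MeOTf, DMPU, −78 to −40 °C
Reagents that add atoms: methyl trifluoromethanesulfonate (COS(=O)(=O)C(F)(F)F)
Why: Deprotonation of the doubly activated CH2 gives the delocalised dienolate 8, and the hard electrophile MeOTf in a dipolar cosolvent alkylates it on oxygen (enolate O-alkylation) to the 1-methoxydiene. The quaternary ketal carbon blocks 1,5-hydrogen shifts and the four substituents slow Diels–Alder dimerisation, but 9 should be used soon after it is made.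

Step 6
Reactants: 10 1,1-dimethoxypropan-2-one; 11 1-phenylethanol (of the enantiomeric series that gives (1R,4S,5S)-16 in step 8)
Product: 12 1-methoxy-1-(1-phenylethoxy)propan-2-one (both epimers at the acetal carbon)
Conditions: TsOH·H2O (2 mol%), cyclohexane, 65 °C, MeOH removed (5 Å MS)
Reagents that add atoms: none
Why: Acid-catalysed transacetalisation driven by removal of methanol; one methoxy group is exchanged and the carbinol stereocentre of 11 is not involved. The new acetal stereocentre does not matter because it is destroyed on ionisation in step 8.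

Step 7
Reactants: 12 1-methoxy-1-(1-phenylethoxy)propan-2-one
Product: 13 triethyl{[3-methoxy-3-(1-phenylethoxy)prop-1-en-2-yl]oxy}silane (both acetal epimers)
Conditions: Et3SiOTf, Et3N, Et2O, 0 °C
Reagents that add atoms: triethylsilyl trifluoromethanesulfonate (CC[Si](CC)(CC)OS(=O)(=O)C(F)(F)F)
Why: Soft enolisation with a silyl triflate and an amine gives the silyl enol ether on the methyl side, the standard preparation of 2-silyloxyacrolein acetals; deprotonation at the acetal carbon is not competitive.

Step 8
Reactants: 9 1-{2-[(tert-butyldiphenylsilyl)oxy]ethyl}-4,5,5-trimethoxy-2-methylcyclopenta-1,3-diene; 13 triethyl{[3-methoxy-3-(1-phenylethoxy)prop-1-en-2-yl]oxy}silane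
Product: 16 (1R,4S,5S)-1-{2-[(tert-butyldiphenylsilyl)oxy]ethyl}-5,8,8-trimethoxy-7-methyl-4-(1-phenylethoxy)bicyclo[3.2.1]oct-6-en-3-one, via allyl cation triflate 14 (not isolated), via ring-open oxocarbenium triflate 15 (not isolated)
Conditions: Me3SiOTf (0.15 equiv), 2,6-di-tert-butyl-4-methylpyridine (0.2 equiv), CH2Cl2, −95 to −78 °C; then Et3N, aq NaHCO3
Reagents that add atoms: none
Why: Me3SiOTf removes the methoxy group of 13, the less hindered and more basic acetal oxygen, and gives the W-shaped cation 14 (alkoxy syn to silyloxy); what follows is the auxiliary-directed (4+3) cycloaddition of 1-alkoxy-2-silyloxyallyl cations known for furan and cyclopentadiene, here asked of a 5,5-disubstituted 1-methoxycyclopentadiene. Bond formation is taken to be stepwise or strongly asynchronous: C1 of the diene, the terminus remote from the methoxy group and the site of the largest HOMO coefficient, attacks the unhindered CH2 terminus of 14 (vinylogous Mukaiyama–Michael addition) to give the methoxy-stabilised cation 15, whose silyl enol ether carbon C4 then bonds to C5 with transfer of Et3Si to triflate, which carries the chain. This second bond closes the six-membered ring C1–C2–C3–C4–C5–C8 in a 6-(enolendo)-exo-trig mode and, counted the other way round, the seven-membered ring C1–C7 in a 7-(enolendo)-endo-trig mode. C1 and C5 are necessarily cis because both bonds form on one face of the planar diene. The C4 alkoxy group should come out equatorial, on the side of the C6–C7 bridge: the ketal methoxy group lying over the incoming three-carbon unit rules out the extended arrangement and any closure with the alkoxy group inside, which leaves the compact, chair-forming closure of the W cation, and the equatorial position is also the thermodynamic one while C8 is a ketal. The absolute sense of C1, C4 and C5 comes from the phenylethoxy group, which keeps its C–H bond in the cation plane and covers one face with phenyl so that C5 bonds to the other face of C4; because the first bond forms far from the auxiliary, selection rests on this closure, and the minor product is a separable diastereomer, not an enantiomer. The step needs orientation (CH2 to C1, not to C5) and face selectivity: the first is secured by the polarisation of the diene through its C5 methoxy group together with the steric demand of the fully substituted C1, the second by the auxiliary.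

Step 9
Reactants: 16 (1R,4S,5S)-1-{2-[(tert-butyldiphenylsilyl)oxy]ethyl}-5,8,8-trimethoxy-7-methyl-4-(1-phenylethoxy)bicyclo[3.2.1]oct-6-en-3-one
Product: 17 (1R,4S,5S)-1-{2-[(tert-butyldiphenylsilyl)oxy]ethyl}-5-methoxy-7-methyl-4-(1-phenylethoxy)bicyclo[3.2.1]oct-6-ene-3,8-dione
Conditions: 3 M aq HCl/THF (1:3), 40 °C
Reagents that add atoms: water (O)
Why: Acid hydrolysis of a dimethyl ketal; the bridging ketal is slowed by the adjacent C5 methoxy group, hence the strong aqueous acid. The primary tert-butyldiphenylsilyl ether and the benzylic ether (its oxygen made less basic by the neighbouring ketone) should survive, and no stereocentre is touched.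

Step 10
Reactants: 17 (1R,4S,5S)-1-{2-[(tert-butyldiphenylsilyl)oxy]ethyl}-5-methoxy-7-methyl-4-(1-phenylethoxy)bicyclo[3.2.1]oct-6-ene-3,8-dione; 18 (3,4-dimethoxyphenyl)boronic acid
Product: 19 (1R,4S,5S,6S,7R)-1-{2-[(tert-butyldiphenylsilyl)oxy]ethyl}-6-(3,4-dimethoxyphenyl)-5-methoxy-7-methyl-4-(1-phenylethoxy)bicyclo[3.2.1]octane-3,8-dione
Conditions: [Rh(cod)OH]2 (5 mol%), dioxane/H2O (10:1), 90 °C
Reagents that add atoms: none
Why: Rhodium-catalysed hydroarylation of a strained bicyclic alkene with an arylboronic acid: the arylrhodium species adds syn across C6=C7 from the exo face, which the planar C8 carbonyl leaves open while the C2–C4 bridge blocks the endo face. Aryl goes to the less substituted C6 and the C7–Rh bond is replaced by C–H with retention (directly or after 1,4-shift to the aryl ring), so aryl and the new hydrogen are exo and the methyl group is pushed endo, which sets C6 and C7 together.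

Step 11
Reactants: 19 (1R,4S,5S,6S,7R)-1-{2-[(tert-butyldiphenylsilyl)oxy]ethyl}-6-(3,4-dimethoxyphenyl)-5-methoxy-7-methyl-4-(1-phenylethoxy)bicyclo[3.2.1]octane-3,8-dione
Product: 20 (1R,4S,5S,6S,7R)-1-{2-[(tert-butyldiphenylsilyl)oxy]ethyl}-6-(3,4-dimethoxyphenyl)-4-hydroxy-5-methoxy-7-methylbicyclo[3.2.1]octane-3,8-dione
Conditions: H2 (1 atm), Pd(OH)2/C, EtOAc, rt
Reagents that add atoms: none
Why: Hydrogenolysis of a benzylic ether; it is placed here because the molecule holds no alkene at this stage and because the later allylic C4–O bond and enol ether would not survive it. C4 keeps its configuration.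

Step 12
Reactants: 20 (1R,4S,5S,6S,7R)-1-{2-[(tert-butyldiphenylsilyl)oxy]ethyl}-6-(3,4-dimethoxyphenyl)-4-hydroxy-5-methoxy-7-methylbicyclo[3.2.1]octane-3,8-dione
Product: 21 (1R,4S,5S,6S,7R)-1-{2-[(tert-butyldiphenylsilyl)oxy]ethyl}-6-(3,4-dimethoxyphenyl)-5-methoxy-7-methyl-4-[(triethylsilyl)oxy]bicyclo[3.2.1]octane-3,8-dione
Conditions: Et3SiOTf, 2,6-lutidine, CH2Cl2, −78 °C
Reagents that add atoms: triethylsilyl trifluoromethanesulfonate (CC[Si](CC)(CC)OS(=O)(=O)C(F)(F)F)
Why: Silylation of a hindered secondary alcohol with a silyl triflate; the equatorial hydroxyl is accessible, and the ether is needed so that a single enolate forms in step 13 and no alkoxide sits β to the C8 ketone.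

Step 13
Reactants: 21 (1R,4S,5S,6S,7R)-1-{2-[(tert-butyldiphenylsilyl)oxy]ethyl}-6-(3,4-dimethoxyphenyl)-5-methoxy-7-methyl-4-[(triethylsilyl)oxy]bicyclo[3.2.1]octane-3,8-dione
Product: 23 (1S,4R,5S,6S,7R)-1-{2-[(tert-butyldiphenylsilyl)oxy]ethyl}-6-(3,4-dimethoxyphenyl)-3,5-dimethoxy-7-methyl-4-[(triethylsilyl)oxy]bicyclo[3.2.1]oct-2-en-8-one, via potassium enolate 22 (not isolated)
Conditions: KN(SiMe3)2, THF, −78 °C; then MeOTf, DMPU, −78 °C
Reagents that add atoms: methyl trifluoromethanesulfonate (COS(=O)(=O)C(F)(F)F)
Why: Kinetic deprotonation of an α-silyloxy ketone takes place at the unoxygenated C2, and the potassium enolate is methylated on oxygen by MeOTf in the presence of DMPU (enolate O-alkylation); C-methylation at the neopentyl C2 is slow. The C8 ketone has no α-hydrogen and C4 is not deprotonated, so its configuration is kept (the descriptor changes only through priorities).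

Step 14
Reactants: 23 (1S,4R,5S,6S,7R)-1-{2-[(tert-butyldiphenylsilyl)oxy]ethyl}-6-(3,4-dimethoxyphenyl)-3,5-dimethoxy-7-methyl-4-[(triethylsilyl)oxy]bicyclo[3.2.1]oct-2-en-8-one
Product: 24 (1S,4R,5S,6S,7R)-1-{2-[(tert-butyldiphenylsilyl)oxy]ethyl}-6-(3,4-dimethoxyphenyl)-4-hydroxy-3,5-dimethoxy-7-methylbicyclo[3.2.1]oct-2-en-8-one
Conditions: HF·pyridine, pyridine, THF, 0 °C
Reagents that add atoms: none
Why: Fluoride cleavage of a triethylsilyl ether with pyridine-buffered HF·pyridine, conditions that leave a tert-butyldiphenylsilyl ether in place and do not hydrolyse a methyl enol ether. The free C4 hydroxyl is never exposed to base, which could open C4–C5 by retro-aldol reaction towards C8.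

Step 15
Reactants: 24 (1S,4R,5S,6S,7R)-1-{2-[(tert-butyldiphenylsilyl)oxy]ethyl}-6-(3,4-dimethoxyphenyl)-4-hydroxy-3,5-dimethoxy-7-methylbicyclo[3.2.1]oct-2-en-8-one
Product: 25 (1S,4S,5S,6S,7R)-1-{2-[(tert-butyldiphenylsilyl)oxy]ethyl}-6-(3,4-dimethoxyphenyl)-3,5-dimethoxy-7-methyl-8-oxobicyclo[3.2.1]oct-2-en-4-yl acetate
Conditions: PPh3, iPrO2CN=NCO2iPr, AcOH, toluene, 0 °C to rt
Reagents that add atoms: acetic acid (CC(=O)O)
Why: Mitsunobu esterification: the equatorial alcohol is activated as its alkoxyphosphonium ion and displaced by acetate with inversion, which places the acetoxy group axial (4S) as in the target. The backside trajectory runs over the six-membered ring between C2 and C8, both sp2 and without substituents there; elimination is impossible (no β-hydrogen on C3 or C5) and SN2′ attack at the electron-rich C2 is disfavoured.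

Step 16
Reactants: 25 (1S,4S,5S,6S,7R)-1-{2-[(tert-butyldiphenylsilyl)oxy]ethyl}-6-(3,4-dimethoxyphenyl)-3,5-dimethoxy-7-methyl-8-oxobicyclo[3.2.1]oct-2-en-4-yl acetate
Product: 26 (1S,4S,5S,6S,7R)-6-(3,4-dimethoxyphenyl)-1-(2-hydroxyethyl)-3,5-dimethoxy-7-methyl-8-oxobicyclo[3.2.1]oct-2-en-4-yl acetate
Conditions: Bu4NF, AcOH (1:1), THF, 0 °C to rt
Reagents that add atoms: none
Why: Fluoride desilylation buffered with acetic acid so that no alkoxide builds up next to the acetate. The liberated alcohol will equilibrate with its five-membered hemiketal to the strained C8 ketone, which does not affect the next step.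

Step 17
Reactants: 26 (1S,4S,5S,6S,7R)-6-(3,4-dimethoxyphenyl)-1-(2-hydroxyethyl)-3,5-dimethoxy-7-methyl-8-oxobicyclo[3.2.1]oct-2-en-4-yl acetate
Product: 27 (1S,4S,5S,6S,7R)-6-(3,4-dimethoxyphenyl)-3,5-dimethoxy-7-methyl-8-oxo-1-(2-oxoethyl)bicyclo[3.2.1]oct-2-en-4-yl acetate
Conditions: Dess–Martin periodinane, pyridine, CH2Cl2, 0 °C
Reagents that add atoms: none
Why: Dess–Martin oxidation of a primary alcohol under buffered, near-neutral conditions that spare the enol ether and the acetate; the open hydroxy ketone is drained from the hemiketal equilibrium.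

Step 18
Reactants: 27 (1S,4S,5S,6S,7R)-6-(3,4-dimethoxyphenyl)-3,5-dimethoxy-7-methyl-8-oxo-1-(2-oxoethyl)bicyclo[3.2.1]oct-2-en-4-yl acetate
Product: 28 (1S,4S,5S,6S,7R)-6-(3,4-dimethoxyphenyl)-3,5-dimethoxy-7-methyl-8-oxo-1-(prop-2-en-1-yl)bicyclo[3.2.1]oct-2-en-4-yl acetate (CNP0221003.1)
Conditions: Ph3PCH3Br, KN(SiMe3)2, THF, 0 °C; then 27, −78 to 0 °C
Reagents that add atoms: methyltriphenylphosphonium bromide (C[P+](c1ccccc1)(c1ccccc1)c1ccccc1.[Br-])
Why: Wittig methylenation: at low temperature the unhindered aldehyde reacts with the non-stabilised ylide far faster than the C8 ketone, which is flanked by two quaternary carbons, or the acetate. No stereocentre is affected and the allyl group is complete.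

## Compound list

1 | 4-[(tert-butyldiphenylsilyl)oxy]butanal | O=CCCCO[Si](c1ccccc1)(c1ccccc1)C(C)(C)C | starting material
2 | but-3-en-2-one | CC(=O)C=C | starting material
3 | 8-[(tert-butyldiphenylsilyl)oxy]octane-2,5-dione | CC(=O)CCC(=O)CCCO[Si](c1ccccc1)(c1ccccc1)C(C)(C)C | intermediate
4 | 2-{2-[(tert-butyldiphenylsilyl)oxy]ethyl}-3-hydroxy-3-methylcyclopentan-1-one (mixture of diastereomers) | O=C1CCC(C)(O)C1CCO[Si](c1ccccc1)(c1ccccc1)C(C)(C)C | intermediate (not isolated)
5 | 2-{2-[(tert-butyldiphenylsilyl)oxy]ethyl}-3-methylcyclopent-2-en-1-one | O=C1CCC(C)=C1CCO[Si](c1ccccc1)(c1ccccc1)C(C)(C)C | intermediate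
6 | 3-{2-[(tert-butyldiphenylsilyl)oxy]ethyl}-2,2-dimethoxy-4-methylcyclopent-3-en-1-ol (racemic) | OC1CC(C)=C(CCO[Si](c2ccccc2)(c2ccccc2)C(C)(C)C)C1(OC)OC | intermediate
7 | 3-{2-[(tert-butyldiphenylsilyl)oxy]ethyl}-2,2-dimethoxy-4-methylcyclopent-3-en-1-one | O=C1CC(C)=C(CCO[Si](c2ccccc2)(c2ccccc2)C(C)(C)C)C1(OC)OC | intermediate
8 | potassium 4-{2-[(tert-butyldiphenylsilyl)oxy]ethyl}-5,5-dimethoxy-3-methylcyclopenta-1,3-dien-1-olate | [K+].[O-]C1=CC(C)=C(CCO[Si](c2ccccc2)(c2ccccc2)C(C)(C)C)C1(OC)OC | intermediate (not isolated)
9 | 1-{2-[(tert-butyldiphenylsilyl)oxy]ethyl}-4,5,5-trimethoxy-2-methylcyclopenta-1,3-diene | COC1=CC(C)=C(CCO[Si](c2ccccc2)(c2ccccc2)C(C)(C)C)C1(OC)OC | intermediate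
10 | 1,1-dimethoxypropan-2-one | CC(=O)C(OC)OC | starting material
11 | 1-phenylethanol (one enantiomer; the auxiliary is drawn without its configuration here and in every compound that carries it) | CC(O)c1ccccc1 | starting material
12 | 1-methoxy-1-(1-phenylethoxy)propan-2-one (both epimers at the acetal carbon) | CC(=O)C(OC)OC(C)c1ccccc1 | intermediate
13 | triethyl{[3-methoxy-3-(1-phenylethoxy)prop-1-en-2-yl]oxy}silane (both acetal epimers) | C=C(O[Si](CC)(CC)CC)C(OC)OC(C)c1ccccc1 | intermediate
14 | 1-(1-phenylethoxy)-2-(triethylsilyloxy)allyl cation (O-alkyl oxocarbenium form, alkoxy syn to silyloxy), trifluoromethanesulfonate | C=C(O[Si](CC)(CC)CC)C=[O+]C(C)c1ccccc1.[O-]S(=O)(=O)C(F)(F)F | intermediate (not isolated)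
15 | ring-open O-methyl oxocarbenium trifluoromethanesulfonate formed by C1–C2 bonding: the 2-methoxycyclopentenylium ring of 9 carrying at its quaternary C1 (R) the (Z)-3-(1-phenylethoxy)-2-(triethylsilyloxy)prop-2-en-1-yl chain | CC(C)(C)[Si](c1ccccc1)(c1ccccc1)OCC[C@]1(C/C(O[Si](CC)(CC)CC)=C/OC(C)c2ccccc2)C(OC)(OC)C(=[O+]C)C=C1C.[O-]S(=O)(=O)C(F)(F)F | intermediate (not isolated)
16 | (1R,4S,5S)-1-{2-[(tert-butyldiphenylsilyl)oxy]ethyl}-5,8,8-trimethoxy-7-methyl-4-(1-phenylethoxy)bicyclo[3.2.1]oct-6-en-3-one (C4 alkoxy equatorial) | CC(C)(C)[Si](c1ccccc1)(c1ccccc1)OCC[C@]12CC(=O)[C@@H](OC(C)c3ccccc3)[C@](OC)(C1(OC)OC)C=C2C | intermediate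
17 | (1R,4S,5S)-1-{2-[(tert-butyldiphenylsilyl)oxy]ethyl}-5-methoxy-7-methyl-4-(1-phenylethoxy)bicyclo[3.2.1]oct-6-ene-3,8-dione | CC(C)(C)[Si](c1ccccc1)(c1ccccc1)OCC[C@]12CC(=O)[C@@H](OC(C)c3ccccc3)[C@](OC)(C1=O)C=C2C | intermediate
18 | (3,4-dimethoxyphenyl)boronic acid | COc1ccc(B(O)O)cc1OC | starting material
19 | (1R,4S,5S,6S,7R)-1-{2-[(tert-butyldiphenylsilyl)oxy]ethyl}-6-(3,4-dimethoxyphenyl)-5-methoxy-7-methyl-4-(1-phenylethoxy)bicyclo[3.2.1]octane-3,8-dione (6-exo-aryl, 7-endo-methyl) | CC(C)(C)[Si](c1ccccc1)(c1ccccc1)OCC[C@]12CC(=O)[C@@H](OC(C)c3ccccc3)[C@](OC)(C1=O)[C@H](c1ccc(OC)c(OC)c1)[C@H]2C | intermediate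
20 | (1R,4S,5S,6S,7R)-1-{2-[(tert-butyldiphenylsilyl)oxy]ethyl}-6-(3,4-dimethoxyphenyl)-4-hydroxy-5-methoxy-7-methylbicyclo[3.2.1]octane-3,8-dione | CC(C)(C)[Si](c1ccccc1)(c1ccccc1)OCC[C@]12CC(=O)[C@@H](O)[C@](OC)(C1=O)[C@H](c1ccc(OC)c(OC)c1)[C@H]2C | intermediate
21 | (1R,4S,5S,6S,7R)-1-{2-[(tert-butyldiphenylsilyl)oxy]ethyl}-6-(3,4-dimethoxyphenyl)-5-methoxy-7-methyl-4-[(triethylsilyl)oxy]bicyclo[3.2.1]octane-3,8-dione | CC(C)(C)[Si](c1ccccc1)(c1ccccc1)OCC[C@]12CC(=O)[C@@H](O[Si](CC)(CC)CC)[C@](OC)(C1=O)[C@H](c1ccc(OC)c(OC)c1)[C@H]2C | intermediate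
22 | potassium C2=C3 enolate of 21 | [K+].CC(C)(C)[Si](c1ccccc1)(c1ccccc1)OCC[C@]12C=C([O-])[C@@H](O[Si](CC)(CC)CC)[C@](OC)(C1=O)[C@H](c1ccc(OC)c(OC)c1)[C@H]2C | intermediate (not isolated)
23 | (1S,4R,5S,6S,7R)-1-{2-[(tert-butyldiphenylsilyl)oxy]ethyl}-6-(3,4-dimethoxyphenyl)-3,5-dimethoxy-7-methyl-4-[(triethylsilyl)oxy]bicyclo[3.2.1]oct-2-en-8-one | CC(C)(C)[Si](c1ccccc1)(c1ccccc1)OCC[C@]12C=C(OC)[C@@H](O[Si](CC)(CC)CC)[C@](OC)(C1=O)[C@H](c1ccc(OC)c(OC)c1)[C@H]2C | intermediate
24 | (1S,4R,5S,6S,7R)-1-{2-[(tert-butyldiphenylsilyl)oxy]ethyl}-6-(3,4-dimethoxyphenyl)-4-hydroxy-3,5-dimethoxy-7-methylbicyclo[3.2.1]oct-2-en-8-one (C4 hydroxyl equatorial) | CC(C)(C)[Si](c1ccccc1)(c1ccccc1)OCC[C@]12C=C(OC)[C@@H](O)[C@](OC)(C1=O)[C@H](c1ccc(OC)c(OC)c1)[C@H]2C | intermediate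
25 | (1S,4S,5S,6S,7R)-1-{2-[(tert-butyldiphenylsilyl)oxy]ethyl}-6-(3,4-dimethoxyphenyl)-3,5-dimethoxy-7-methyl-8-oxobicyclo[3.2.1]oct-2-en-4-yl acetate (C4 acetoxy axial) | CC(C)(C)[Si](c1ccccc1)(c1ccccc1)OCC[C@]12C=C(OC)[C@H](OC(C)=O)[C@](OC)(C1=O)[C@H](c1ccc(OC)c(OC)c1)[C@H]2C | intermediate
26 | (1S,4S,5S,6S,7R)-6-(3,4-dimethoxyphenyl)-1-(2-hydroxyethyl)-3,5-dimethoxy-7-methyl-8-oxobicyclo[3.2.1]oct-2-en-4-yl acetate | OCC[C@]12C=C(OC)[C@H](OC(C)=O)[C@](OC)(C1=O)[C@H](c1ccc(OC)c(OC)c1)[C@H]2C | intermediate
27 | (1S,4S,5S,6S,7R)-6-(3,4-dimethoxyphenyl)-3,5-dimethoxy-7-methyl-8-oxo-1-(2-oxoethyl)bicyclo[3.2.1]oct-2-en-4-yl acetate | O=CC[C@]12C=C(OC)[C@H](OC(C)=O)[C@](OC)(C1=O)[C@H](c1ccc(OC)c(OC)c1)[C@H]2C | intermediate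
28 | (1S,4S,5S,6S,7R)-6-(3,4-dimethoxyphenyl)-3,5-dimethoxy-7-methyl-8-oxo-1-(prop-2-en-1-yl)bicyclo[3.2.1]oct-2-en-4-yl acetate (CNP0221003.1) | C=CC[C@]12C=C(OC)[C@H](OC(C)=O)[C@](OC)(C1=O)[C@H](c1ccc(OC)c(OC)c1)[C@H]2C | target

## Step count and least certain steps

Total step count: 18. Longest linear sequence: 16 steps (steps 1–5 and 8–18); the acetal branch is steps 6–7.

**Step 8 (key step).** Several things may go wrong:
- bonding in the reverse orientation (acetal carbon to C1), since the oxocarbenium carbon is the more charged terminus of 14;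
- capture of the intermediate cation at C7 (a five-membered, (3+2)-type closure) or loss of the silyl group before closure, leaving an open-chain ketone;
- attack through the unsubstituted enol ether carbon C6 of the diene;
- weak face selection, because the first bond forms far from the auxiliary;
- closure with the alkoxy group axial, which base equilibration at the ketal stage should correct, the equatorial position being the stable one there.

Fallback: generate the three-carbon unit as an oxyallyl zwitterion under basic, protic conditions, which is less electrophilic and closer to concerted, and avoids the Lewis acid. 1-Phenylethanol 11 (enantiomer chosen to give (1R,4S,5S)-16) is added to epichlorohydrin (BF3·OEt2) to give 1-chloro-3-(1-phenylethoxy)propan-2-ol F1, which is oxidised (Dess–Martin periodinane) to 1-chloro-3-(1-phenylethoxy)propan-2-one F2. F2 and diene 9 with Et3N in 2,2,2-trifluoroethanol should give the cycloadduct directly. This sets out from 9 (and 11) and returns at 16.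

**Step 10.** The arylrhodium species may fail to insert into a trisubstituted alkene flanked by two quaternary bridgeheads; aryl addition to the strained C8 ketone and slow epimerisation at C4 in hot aqueous medium are competing processes. Fallback: a Heck arylation followed by hydrogenation. From 17, 4-iodo-1,2-dimethoxybenzene with Pd(OAc)2, PPh3 and Et3N in DMF should give, by exo carbopalladation and β-hydride loss towards the methyl group (the only syn hydrogen available), (1R,4S,5S,6R)-1-{2-[(tert-butyldiphenylsilyl)oxy]ethyl}-6-(3,4-dimethoxyphenyl)-5-methoxy-7-methylidene-4-(1-phenylethoxy)bicyclo[3.2.1]octane-3,8-dione F3. Hydrogenation of F3 over Pd(OH)2/C adds hydrogen to the exocyclic alkene from the exo face (methyl endo) and removes the phenylethyl group in the same operation. This returns at 20 and replaces steps 10 and 11.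

**Step 15.** Acylation with retention through an acyloxyphosphonium pathway, or no reaction, because the carbinol carbon sits next to the quaternary C5. Fallback: separate activation and displacement. From 24, chloromethanesulfonyl chloride and pyridine give (1S,4R,5S,6S,7R)-1-{2-[(tert-butyldiphenylsilyl)oxy]ethyl}-6-(3,4-dimethoxyphenyl)-3,5-dimethoxy-7-methyl-8-oxobicyclo[3.2.1]oct-2-en-4-yl chloromethanesulfonate F4, an isolable leaving group of the kind used for hindered alcohols that resist the Mitsunobu reaction. CsOAc with 18-crown-6 in toluene then displaces it with inversion. This returns at 25.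

**Step 13.** C-methylation of the enolate, or partial enolisation towards C4 with loss of the C4 configuration. Fallback: make the enol ether from a diosphenol, where the regiochemistry is fixed. From 20, Dess–Martin oxidation gives the 3,4-dione, which can enolise only towards C2: (1S,5R,6S,7R)-1-{2-[(tert-butyldiphenylsilyl)oxy]ethyl}-6-(3,4-dimethoxyphenyl)-3-hydroxy-5-methoxy-7-methylbicyclo[3.2.1]oct-2-ene-4,8-dione F5. Me2SO4 and K2CO3 in acetone give the methoxy enone (1S,5R,6S,7R)-1-{2-[(tert-butyldiphenylsilyl)oxy]ethyl}-6-(3,4-dimethoxyphenyl)-3,5-dimethoxy-7-methylbicyclo[3.2.1]oct-2-ene-4,8-dione F6. Reduction of F6 with NaBH4 and CeCl3·7H2O in MeOH at −78 °C (conditions that favour the conjugated carbonyl over the isolated C8 ketone) should deliver hydride from the open face next to C8 and give the equatorial alcohol. This returns at 24 and replaces steps 12–14; its own weak point is the competition of the C8 ketone.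

**Step 5.** C-methylation of the dienolate at the carbon α to the carbonyl, and Diels–Alder dimerisation of the diene on standing. Fallback: the acid-catalysed dienol ether synthesis used for steroid enones. From 7, DBU moves the double bond into conjugation to give 5,5-dimethoxy-4-{2-[(tert-butyldiphenylsilyl)oxy]ethyl}-3-methylcyclopent-2-en-1-one F7. Trimethyl orthoformate with catalytic pyridinium p-toluenesulfonate, quenched with Et3N, converts the enone carbonyl of F7 to the methoxy-substituted cation, which loses the γ-hydrogen. The existing ketal, deactivated by the neighbouring carbonyl, is not involved. This returns at 9.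

## Further compounds

F1 | step 8 | 1-chloro-3-(1-phenylethoxy)propan-2-ol (both carbinol epimers) | OC(CCl)COC(C)c1ccccc1
F2 | step 8 | 1-chloro-3-(1-phenylethoxy)propan-2-one | O=C(CCl)COC(C)c1ccccc1
F3 | step 10 | (1R,4S,5S,6R)-1-{2-[(tert-butyldiphenylsilyl)oxy]ethyl}-6-(3,4-dimethoxyphenyl)-5-methoxy-7-methylidene-4-(1-phenylethoxy)bicyclo[3.2.1]octane-3,8-dione | CC(C)(C)[Si](c1ccccc1)(c1ccccc1)OCC[C@]12CC(=O)[C@@H](OC(C)c3ccccc3)[C@](OC)(C1=O)[C@H](c1ccc(OC)c(OC)c1)C2=C
F4 | step 15 | (1S,4R,5S,6S,7R)-1-{2-[(tert-butyldiphenylsilyl)oxy]ethyl}-6-(3,4-dimethoxyphenyl)-3,5-dimethoxy-7-methyl-8-oxobicyclo[3.2.1]oct-2-en-4-yl chloromethanesulfonate | CC(C)(C)[Si](c1ccccc1)(c1ccccc1)OCC[C@]12C=C(OC)[C@@H](OS(=O)(=O)CCl)[C@](OC)(C1=O)[C@H](c1ccc(OC)c(OC)c1)[C@H]2C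
F5 | step 13 | (1S,5R,6S,7R)-1-{2-[(tert-butyldiphenylsilyl)oxy]ethyl}-6-(3,4-dimethoxyphenyl)-3-hydroxy-5-methoxy-7-methylbicyclo[3.2.1]oct-2-ene-4,8-dione | CC(C)(C)[Si](c1ccccc1)(c1ccccc1)OCC[C@]12C=C(O)C(=O)[C@](OC)(C1=O)[C@H](c1ccc(OC)c(OC)c1)[C@H]2C
F6 | step 13 | (1S,5R,6S,7R)-1-{2-[(tert-butyldiphenylsilyl)oxy]ethyl}-6-(3,4-dimethoxyphenyl)-3,5-dimethoxy-7-methylbicyclo[3.2.1]oct-2-ene-4,8-dione | CC(C)(C)[Si](c1ccccc1)(c1ccccc1)OCC[C@]12C=C(OC)C(=O)[C@](OC)(C1=O)[C@H](c1ccc(OC)c(OC)c1)[C@H]2C
F7 | step 5 | 5,5-dimethoxy-4-{2-[(tert-butyldiphenylsilyl)oxy]ethyl}-3-methylcyclopent-2-en-1-one (racemic) | COC1(OC)C(=O)C=C(C)C1CCO[Si](c1ccccc1)(c1ccccc1)C(C)(C)C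
A1 | alternative 1 | 1-allyl-6-(3,4-dimethoxyphenyl)-1-formyl-3-methoxy-7-methyl-5-oxocyclohept-2-en-4-yl acetate (stereocentres as in 28) | C=CC[C@@]1(C=O)C=C(OC)[C@H](OC(C)=O)C(=O)[C@H](c2ccc(OC)c(OC)c2)[C@H]1C
A2 | alternative 1 | C5 bridgehead alcohol, the O-demethyl analogue of 28 | C=CC[C@]12C=C(OC)[C@H](OC(C)=O)[C@](O)(C1=O)[C@H](c1ccc(OC)c(OC)c1)[C@H]2C
A3 | alternative 2 | 6-endo-(2-acetoxy-1-methoxyvinyl)-1-{2-[(tert-butyldimethylsilyl)oxy]ethyl}-3-methoxy-5-methylbicyclo[3.1.0]hex-3-en-2-one (acetoxy cis to the cyclopropane) | CC(C)(C)[Si](C)(C)OCC[C@]12C(=O)C(OC)=C[C@@]1(C)[C@H]2/C(OC)=C\OC(C)=O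
A4 | alternative 2 | 1-{2-[(tert-butyldimethylsilyl)oxy]ethyl}-3,5-dimethoxy-7-methyl-8-oxobicyclo[3.2.1]octa-2,6-dien-4-yl acetate | CC(C)(C)[Si](C)(C)OCC[C@]12C=C(OC)[C@H](OC(C)=O)[C@](OC)(C1=O)C=C2C
A5 | alternative 3 | (1Z,4E)-4-{2-[(tert-butyldimethylsilyl)oxy]ethyl}-1-(3,4-dimethoxyphenyl)-2-methoxyhexa-1,4-dien-3-one | C/C=C(CCO[Si](C)(C)C(C)(C)C)/C(=O)/C(OC)=C/c1ccc(OC)c(OC)c1
A6 | alternative 3 | tributyl[(2Z)-3-(methoxymethoxy)prop-2-en-1-yl]stannane | CCCC[Sn](CCCC)(CCCC)C/C=C\OCOC
A7 | alternative 3 | 2-{2-[(tert-butyldimethylsilyl)oxy]ethyl}-4-(3,4-dimethoxyphenyl)-5-methoxy-5-[1-(methoxymethoxy)allyl]-3-methylcyclopentan-1-one | C=C[C@H](OCOC)[C@]1(OC)C(=O)[C@@H](CCO[Si](C)(C)C(C)(C)C)[C@H](C)[C@H]1c1ccc(OC)c(OC)c1
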